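**Assumption (one line):** (S)-3-hydroxy-γ-butyrolactone is treated as a commodity enantiopure building block, and reagents that leave non-hydrogen atoms in a product are numbered as compounds.

## Retrosynthetic overview

1. Target ⇐ desilylation of a 6-prenylflavanone whose C6–prenyl bond comes from an aromatic Claisen [3,3] rearrangement of the 7-O-(1,1-dimethylallyl) ether (key sigmatropic step).
2. Flavanone C ring (O1–C2) ⇐ intramolecular Mitsunobu closure (inversion) of an (R)-β-hydroxy ketone, made from an A-ring aryllithium (from phloroglucinol) and a Weinreb amide.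
3. (R)-benzylic carbinol ⇐ syn-1,3-reduction of an aryl ketone directed by the carbinol of (S)-3-hydroxy-γ-butyrolactone; the lactone C=O, CH2 and CHOH carbons become C2, C3 and C4, and its CH2O carbon is cleaved off.
4. B-ring 2H-chromene ⇐ 4-bromoresorcinol + prenal by condensation and oxa-6π electrocyclization.
5. Ring order: chromene pyran ring first (step 1), pyranone C ring second (step 12); both benzene rings are bought.

Abbreviation: **Ar** = 2,2-dimethyl-7-(triisopropylsilyloxy)-2H-chromen-6-yl.

## Route

**Step 1**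
Reactants: 1 (4-bromoresorcinol), 2 (3-methylbut-2-enal, prenal)
Product: 3 (6-bromo-2,2-dimethyl-2H-chromen-7-ol)
Conditions: ethylenediamine diacetate (10 mol %), PhMe, 110 °C
Reagents that add atoms: none
Why: Knoevenagel-type C-alkylation at C6 of the resorcinol (the flanked C2 reacts less; minor isomers removed), dehydration to an o-quinone methide and oxa-6π electrocyclization give the chromene, with Br marking the future C1′.

**Step 2**
Reactants: 3, 4 (triisopropylsilyl chloride)
Product: 5 ((6-bromo-2,2-dimethyl-2H-chromen-7-yloxy)triisopropylsilane, Ar–Br)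
Conditions: TIPSCl, imidazole, DMF, 40 °C
Reagents that add atoms: 4, TIPSCl, CC(C)[Si](Cl)(C(C)C)C(C)C
Why: Phenol silylation; the bulky TIPS ether tolerates organolithiums and is removable at the end with buffered fluoride.

**Step 3**
Reactants: 5, 6 ((S)-3-hydroxy-γ-butyrolactone)
Product: 7 ((S)-1-Ar-3,4-dihydroxybutan-1-one, in equilibrium with its cyclic hemiketal)
Conditions: 5, t-BuLi (2 equiv), Et2O, −78 °C; then lithium alkoxide of 6 (6 + LiHMDS, THF), −78 → −40 °C; aq NH4Cl
Reagents that add atoms: none
Why: Br–Li exchange and acyl substitution on the lactone; the tetrahedral lactolate prevents over-addition and the bought stereocentre is untouched.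

**Step 4**
Reactants: 7
Product: 8 ((1R,3S)-1-Ar-butane-1,3,4-triol)
Conditions: Et2BOMe (2.2 equiv), THF–MeOH 4:1, −78 °C; NaBH4; MeOH azeotrope
Reagents that add atoms: none
Why: Narasaka–Prasad reduction: axial hydride delivery to the boron chelate gives the syn-1,3-diol, so the bought (S)-carbinol sets the new benzylic centre as R (typically >95:5).

**Step 5**
Reactants: 8
Product: 9 ((R)-3-Ar-3-hydroxypropanal)
Conditions: NaIO4, THF–pH 7 buffer, 0 °C; used crude
Reagents that add atoms: none
Why: Malaprade cleavage of the terminal 1,2-diol only; the controlling carbinol carbon becomes the aldehyde carbon (future C4) and the benzylic centre is not touched.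

**Step 6**
Reactants: 9, 10 (sodium chlorite)
Product: 11 ((R)-3-Ar-3-hydroxypropanoic acid)
Conditions: NaClO2, NaH2PO4, 2-methyl-2-butene (excess), t-BuOH–H2O, 0 °C
Reagents that add atoms: 10, sodium chlorite, [Na+].[O-]Cl=O
Why: Pinnick oxidation; the HOCl scavenger protects the chromene alkene and electron-rich ring, and the stereocentre is not involved.

**Step 7**
Reactants: 11, 12 (N,O-dimethylhydroxylamine hydrochloride)
Product: 13 ((R)-3-Ar-3-hydroxy-N-methoxy-N-methylpropanamide)
Conditions: MeNHOMe·HCl, EDC·HCl, HOBt, NMM, CH2Cl2, 0 °C → rt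
Reagents that add atoms: 12, N,O-dimethylhydroxylamine hydrochloride, CNOC.Cl
Why: Carbodiimide amide coupling gives a Weinreb amide that reacts with an aryllithium at −78 °C; the free β-OH is tolerated.

**Step 8**
Reactants: 14 (phloroglucinol), 15 (allyl bromide)
Product: 16 (1,3,5-tris(allyloxy)benzene)
Conditions: allyl bromide (3.6 equiv), K2CO3, DMF, 50 °C
Reagents that add atoms: 15, allyl bromide, C=CCBr
Why: Williamson O-allylation; allyl ethers survive aryllithium chemistry at −78 °C and come off later under neutral Pd(0) conditions.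

**Step 9**
Reactants: 16, 17 (N-bromosuccinimide)
Product: 18 (2-bromo-1,3,5-tris(allyloxy)benzene)
Conditions: NBS (1.0 equiv), CH2Cl2, −20 °C
Reagents that add atoms: 17, NBS, O=C1CCC(=O)N1Br
Why: Electrophilic aromatic monobromination of a very electron-rich ring with three equivalent positions.

**Step 10**
Reactants: 13, 18
Product: 19 ((R)-3-Ar-3-hydroxy-1-[2,4,6-tris(allyloxy)phenyl]propan-1-one)
Conditions: 18, n-BuLi, THF, −78 °C; then 13 (pre-treated with i-PrMgCl, 1 equiv), −78 → −40 °C; AcOH quench
Reagents that add atoms: none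
Why: Br–Li exchange then Weinreb ketone synthesis; the chelated tetrahedral intermediate stops at the ketone and the β-OH is carried as its alkoxide.

**Step 11**
Reactants: 19
Product: 20 ((R)-3-Ar-3-hydroxy-1-(2,4,6-trihydroxyphenyl)propan-1-one)
Conditions: Pd(PPh3)4 (5 mol %), PhSiH3, CH2Cl2, rt; used directly
Reagents that add atoms: none
Why: Tsuji–Trost deallylation under neutral conditions frees the three phenols without touching the TIPS ether, the chromene or the carbinol.

**Step 12**
Reactants: 20
Product: 21 ((2S)-2-Ar-5,7-dihydroxychroman-4-one)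
Conditions: PPh3, DIAD, PhMe–THF (0.01 M), −20 → 0 °C
Reagents that add atoms: none
Why: Intramolecular Mitsunobu etherification by an ortho-phenol; SN2 inversion turns the (R)-carbinol into the (2S)-flavanone, and the symmetric A ring gives one regioisomer.

**Step 13**
Reactants: 21, 22 (tert-butyl 2-methylbut-3-en-2-yl carbonate)
Product: 23 ((2S)-2-Ar-5-hydroxy-7-(2-methylbut-3-en-2-yloxy)chroman-4-one)
Conditions: 22, Pd(PPh3)4 (2 mol %), THF, 0 °C, short reaction time
Reagents that add atoms: 22, tert-butyl 2-methylbut-3-en-2-yl carbonate, C=CC(C)(C)OC(=O)OC(C)(C)C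
Why: Pd-catalysed decarboxylative O-allylation (Tsuji–Trost) of the free 7-OH at the tertiary terminus gives the 1,1-dimethylallyl ether; the chelated 5-OH does not react.

**Step 14**
Reactants: 23
Product: 24 ((2S)-2-Ar-5,7-dihydroxy-6-(3-methylbut-2-enyl)chroman-4-one)
Conditions: PhMe, 100 °C
Reagents that add atoms: none
Why: Aromatic Claisen [3,3] rearrangement then tautomerisation; the 5-OH···O=C4 chelate gives the C6–C7 bond more double-bond character, so the prenyl group is expected mainly at C6 (minor C8 isomer separated), and C2 is not involved.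

**Step 15**
Reactants: 24
Product: 25 (target)
Conditions: TBAF, AcOH (1:1), THF, 0 °C
Reagents that add atoms: none
Why: Fluoride desilylation of the aryl TIPS ether, buffered to avoid base-induced flavanone ring-opening and loss of the C2 configuration.

## Compound list

1 | 4-bromoresorcinol | Oc1ccc(Br)c(O)c1 | starting material
2 | 3-methylbut-2-enal | CC(C)=CC=O | starting material
3 | 6-bromo-2,2-dimethyl-2H-chromen-7-ol | CC1(C)C=Cc2cc(Br)c(O)cc2O1 | intermediate
4 | triisopropylsilyl chloride | CC(C)[Si](Cl)(C(C)C)C(C)C | starting material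
5 | (6-bromo-2,2-dimethyl-2H-chromen-7-yloxy)triisopropylsilane | CC1(C)C=Cc2cc(Br)c(O[Si](C(C)C)(C(C)C)C(C)C)cc2O1 | intermediate
6 | (S)-3-hydroxy-γ-butyrolactone | O=C1C[C@H](O)CO1 | starting material
7 | (S)-1-Ar-3,4-dihydroxybutan-1-one | OC[C@@H](O)CC(=O)c1cc2c(cc1O[Si](C(C)C)(C(C)C)C(C)C)OC(C)(C)C=C2 | intermediate
8 | (1R,3S)-1-Ar-butane-1,3,4-triol | OC[C@@H](O)C[C@@H](O)c1cc2c(cc1O[Si](C(C)C)(C(C)C)C(C)C)OC(C)(C)C=C2 | intermediate
9 | (R)-3-Ar-3-hydroxypropanal | O=CC[C@@H](O)c1cc2c(cc1O[Si](C(C)C)(C(C)C)C(C)C)OC(C)(C)C=C2 | intermediate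
10 | sodium chlorite | [Na+].[O-]Cl=O | starting material
11 | (R)-3-Ar-3-hydroxypropanoic acid | OC(=O)C[C@@H](O)c1cc2c(cc1O[Si](C(C)C)(C(C)C)C(C)C)OC(C)(C)C=C2 | intermediate
12 | N,O-dimethylhydroxylamine hydrochloride | CNOC.Cl | starting material
13 | (R)-3-Ar-3-hydroxy-N-methoxy-N-methylpropanamide | CON(C)C(=O)C[C@@H](O)c1cc2c(cc1O[Si](C(C)C)(C(C)C)C(C)C)OC(C)(C)C=C2 | intermediate
14 | phloroglucinol | Oc1cc(O)cc(O)c1 | starting material
15 | allyl bromide | C=CCBr | starting material
16 | 1,3,5-tris(allyloxy)benzene | C=CCOc1cc(OCC=C)cc(OCC=C)c1 | intermediate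
17 | N-bromosuccinimide | O=C1CCC(=O)N1Br | starting material
18 | 2-bromo-1,3,5-tris(allyloxy)benzene | C=CCOc1cc(OCC=C)c(Br)c(OCC=C)c1 | intermediate
19 | (R)-3-Ar-3-hydroxy-1-[2,4,6-tris(allyloxy)phenyl]propan-1-one | C=CCOc1cc(OCC=C)c(C(=O)C[C@@H](O)c2cc3c(cc2O[Si](C(C)C)(C(C)C)C(C)C)OC(C)(C)C=C3)c(OCC=C)c1 | intermediate
20 | (R)-3-Ar-3-hydroxy-1-(2,4,6-trihydroxyphenyl)propan-1-one | O=C(C[C@@H](O)c1cc2c(cc1O[Si](C(C)C)(C(C)C)C(C)C)OC(C)(C)C=C2)c1c(O)cc(O)cc1O | intermediate
21 | (2S)-2-Ar-5,7-dihydroxychroman-4-one | O=C1C[C@@H](c2cc3c(cc2O[Si](C(C)C)(C(C)C)C(C)C)OC(C)(C)C=C3)Oc2cc(O)cc(O)c21 | intermediate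
22 | tert-butyl 2-methylbut-3-en-2-yl carbonate | C=CC(C)(C)OC(=O)OC(C)(C)C | starting material
23 | (2S)-2-Ar-5-hydroxy-7-(2-methylbut-3-en-2-yloxy)chroman-4-one | O=C1C[C@@H](c2cc3c(cc2O[Si](C(C)C)(C(C)C)C(C)C)OC(C)(C)C=C3)Oc2cc(OC(C)(C)C=C)cc(O)c21 | intermediate
24 | (2S)-2-Ar-5,7-dihydroxy-6-(3-methylbut-2-enyl)chroman-4-one | O=C1C[C@@H](c2cc3c(cc2O[Si](C(C)C)(C(C)C)C(C)C)OC(C)(C)C=C3)Oc2cc(O)c(CC=C(C)C)c(O)c21 | intermediate
25 | target | CC(C)=CCc1c(O)cc2c(c1O)C(=O)C[C@@H](c1cc3c(cc1O)OC(C)(C)C=C3)O2 | target

## Summary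

Total steps: 15.
Longest linear sequence: 13 (steps 1–7, then 10–15, from 4-bromoresorcinol).

Three steps most likely to fail, each with a fallback that changes the approach:

1. **Step 12 (Mitsunobu closure).** The 2-silyloxy-4-alkoxybenzylic carbinol can ionise, which would erode ee and give chalcone by elimination. Fallback: make the (S)-carbinol instead (anti-selective Me4NBH(OAc)3 reduction of 7, or start from ent-6) and form the O1–aryl bond with retention by Pd- or Cu-catalysed intramolecular O-arylation onto a 2-bromo A ring at the 1,3-diol (flavan-4-ol) stage, then oxidise C4–OH.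

2. **Step 14 (Claisen regiochemistry, C6 versus C8; also branched versus linear ether in step 13).** Fallback: put the prenyl group on the A-ring fragment before coupling (lithiate 16, transmetalate to copper, prenyl bromide, then brominate). The 6- versus 8-prenyl outcome is then decided by which ortho-OH closes in the Mitsunobu step (the less hindered one gives 6-prenyl), and the isomers are separated.

3. **Step 3 (aryllithium on the unprotected hydroxy-lactone).** Risks are silyl migration in the ortho-silyloxy aryllithium, enolisation of the lactone, and dehydration of the hemiketal to a furan. Fallback: reverse the polarity. Quench the aryllithium with DMF to give Ar–CHO, run a boron aldol with the O-protected methyl ketone from ethyl lactate (enantiomer chosen to give the configuration of 11 by 1,4-induction), unmask the α-OH and cleave the α-hydroxy ketone with NaIO4 to reach acid 11 directly.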